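Read two rates off the red run and set them against each other.

- red: starting material 0.15 M; coupling partner 0.30 M; free catalyst 0.60 mM; run made earlier
- flask: starting material 0.30 M; coupling partner 0.300 M; free catalyst 0.60 mM; time 40 h

red run (percent of the starting material charged)

| time / h | target / % | over-reaction product / % |
|---|---|---|
| 1.00 | 13.2 | 0.3 |
| 1.50 | 18.4 | 1.2 |
| 2.50 | 26.3 | 4.0 |
| 4.00 | 35.8 | 8.4 |
| 8.00 | 44.1 | 21.8 |
| 12.0 | 44.2 | 32.7 |

(scatter of a reading: 0.5 percentage points)

- why nothing more happens at 40 h, or that something still does (forward and back rates have come level / all of the starting material has reacted / no working catalyst is left / the coupling partner has run out first / it is still moving)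
- the target standing at 40 h, as a percentage of the starting material charged
- the over-reaction product standing at 40 h, as a percentage of the starting material charged

- the numbers in the tables scatter by 0.5 percentage points (one standard deviation)
- the reaction counts as stopped when no species that holds the starting material changes by six tenths of a point or more over the second half of the time

The first reading gives a making rate of 0.0203 M h⁻¹ at the charged c(coupling partner). From 4.00 h to 8.00 h, the over-reaction product grows as 0.431 M⁻¹ h⁻¹ times c(target) times c(coupling partner).

As a rough model, I let making scale with c(coupling partner) and ignore c(starting material). Then c(coupling partner) cancels, and you get the target ceiling, the c(target) at which use equals making: 0.157 M.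

The red run shows how rough this is. From 8.00 h to 12.0 h the target readings stay level, so making is near the over-reaction product's growth of 0.00409 M h⁻¹. That is less than the 0.0103 M h⁻¹ this model gives, so in the red run making falls with c(starting material) too.

Write Q for the ceiling, P for c(target) and O for c(over-reaction product). Integrating gives O = -P - Q ln(1 - P/Q). Coupling partner is the limiting reagent, so P + 2O equals its charge once it is spent.

Solving for this flask gives c(target) 0.115 M. That is 38.3% target and 30.8% over-reaction product. Coupling partner decays at up to 0.117 h⁻¹, so at least 9.63% remains at 20.0 h and 0.927% at 40 h. I expect this flask to be still moving.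

The forecast says it is still moving, with 44% target and 27% over-reaction product: “nearly finished but technically still moving”.

The flask gives it is still moving, with 34.7% target and 31.3% over-reaction product.

    catalyst intermediate D → free catalyst + target (k = 26.0 min⁻¹)
    coupling partner + free catalyst ⇌ catalyst intermediate A (K = 1.50 M⁻¹, k = 4.20 M⁻¹ min⁻¹)
    coupling partner + target → over-reaction product (k = 0.00670 M⁻¹ min⁻¹)
    starting material + catalyst intermediate C ⇌ catalyst intermediate D (K = 1.80 M⁻¹, k = 1800 M⁻¹ min⁻¹)
    catalyst intermediate B ⇌ by-product + catalyst intermediate C (K = 0.140 M, k = 18.0 min⁻¹)
    catalyst intermediate A ⇌ catalyst intermediate B (K = 0.420, k = 110 min⁻¹)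

In this flask, target is made 2.11 times as fast as it is used up at 5.72 h, and at 40 h it stands at 0.104 M, which is 66.3% of the ceiling. The neighbour flask with 0.0024 M of free catalyst, if making scales with catalyst, has a ceiling of 0.627 M; the same balance then gives 70.2% target, and that flask holds 61.7%.

The runs were generated by integration from invented constants, noise included.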